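## Structural features

The target 31 is a C25 terpenoid built on a trans-fused labdane decalin (ring A: C1–C5, C10; ring B: C5–C10). The decalin carries a β-methyl on C10, an α-hydroxymethyl (C18) and a β-methyl (C19) on C4, an equatorial 6α-hydroxyl, and a tertiary 8α-hydroxyl geminal to the axial β-methyl C17. C9 bears a β side chain C11–C12–C13; C13 carries the exocyclic methylene C16 and is followed by the carbinols C14 and C15 and by C5' of a 4'-methylbut-2'-en-4'-olide (O1', C2'=O, C3'=C4', C5'). There are nine stereocentres: C4, C5, C6, C8, C9 and C10 are contiguous on the decalin, and C14, C15 and C5' form an all-syn (14S,15R,5'R) oxygenated triad separated from the ring by the methylenes C11 and C12. The fragile groups are the butenolide (acidic C5'–H, base-induced epimerisation or opening, translactonisation onto free O15 or O14), the tertiary C8 alcohol (it closes a tetrahydrofuran onto any electrophilic C12), the allylic C14 alcohol, and the α-alkoxy aldehydes met on the way. The real difficulty lies in three places: oxygenating only C18 of the two geminal methyls on C4, joining the hindered decalin to a densely oxygenated four-carbon unit at the unactivated C12–C13 bond, and introducing the base-sensitive butenolide late with the correct C5' configuration. The key step exploits the attachment of the butenolide through C5' to the oxygen-bearing C15: the C4'–C5' and O1'–C2' bonds can both come from a C5' aldehyde and a Z-configured C2'–C4' enoate nucleophile, with the C15 oxygen steering the new centre.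

## Logic of the disconnections

31 ⇒ 30 ⇒ 29. Only heteroatom–protecting-group bonds are cut: four O–Si bonds, then the O15–benzyl bond. The butenolide and the free diol are exposed last, so all five hydroxyls stay inert during the C–C bond formations. Both removals must run without base: fluoride under buffered acidic conditions and an oxidative ether cleavage at neutral pH.

29 ⇒ 24 + 26. The C4'–C5' and O1'–C2' bonds are cut, which opens the butenolide and removes the C5' stereocentre. The lactone then appears only in the last C–C bond-forming step, and the problem is reduced to an α-alkoxy aldehyde and a four-carbon reagent. The forward step must give the 15,5'-syn isomer, so in 24 O15 carries a chelating 4-methoxybenzyl (PMB) ether and O14 a bulky, non-chelating tert-butyldimethylsilyl (TBS) ether; the nucleophile must be Z so that the alkoxide reaches the ester.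

26 ⇒ 25. The C3–I and C2–H bonds are cut. The iodo enoate is the stable precursor of the alkenylmagnesium, and 25 is commercial. The forward hydroiodination must be anti so that iodine ends up cis to the ester.

24 ⇒ 23 ⇒ 22. The aldehyde is taken back to the primary alcohol, and the O15–CH2Ar and O5'–H bonds are traced to one arylidene acetal spanning O15 and O5'. One group then protects both oxygens through the coupling and releases, in a single reduction, exactly the pattern the key step needs. This replaces the task of telling apart two nearly identical ester termini. The forward reduction must cleave the acetal C–O5' bond and not C–O15.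

22 ⇒ 21. The C13=C16 bond is cut to a C13 ketone, so the 1,1-disubstituted alkene becomes the product of an acylation. The methylenation must be non-basic, because C14 is an enolisable α-silyloxy centre with a β-oxygen.

21 ⇒ 14 + 19. The C12–C13 bond is cut. It is the only bond between ring and oxygenated chain that is flanked by a plain methylene, and cutting it gives a decalin nucleophile with six stereocentres and a four-carbon electrophile with two. The forward step needs a primary alkyllithium that adds only once (hence the N-methoxy-N-methyl amide in 19) and leaves the silyl ethers alone; O8 must be protected.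

19 ⇒ 18 ⇒ 17 ⇒ 16 ⇒ 15. No C–C bond is cut; the amide, the acetal and the silyl ether are removed in turn and C5' returns to the ester oxidation level. 15 already holds C14 and C15 with the required threo relationship and absolute configuration, and its C2 symmetry makes the first protection unambiguous. The forward sequence needs a reduction that touches only the ester next to the free hydroxyl.

14 ⇒ 13 ⇒ 12 ⇒ 11 ⇒ 10. The C12–I bond is traced back to the C12 carbonyl of a lactone that also masks O8. The lactone survives the C18 chemistry and reveals C12 and O8 together. O8 must be silylated before C12 becomes electrophilic, otherwise the C8–O–C12 tetrahydrofuran forms; hence both hydroxyls are silylated and the primary one is released selectively.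

10 ⇒ 9 ⇒ 8 ⇒ 6. The C18–O bond is cut back, through a C18–Si bond, to a C18–H bond. This removes the C4 stereocentre and returns the hydroxymethyl group to one of two geminal methyls, so an abundant 6α-hydroxy labdane can be used. The forward step must select the α-methyl; the syn-pentane-related 6α oxygen directs it, and the lactone keeps O8 out of the way.

6 ⇒ 5 ⇒ 4 ⇒ 2 ⇒ 1. The lactone is opened to the triol; the C8–O and one C17–H bond are cut back to the exocyclic C8=C17 alkene; the C12–O bond is cut back to the C12–C13 bond of a methyl ketone; that ketone is reconnected with C14 and C15 to the vinyl carbinol of 1. 1 supplies C5, C6, C9 and C10 with the right configuration. The forward steps need α-face oxygenation at C8, migration of C12 rather than methyl, and oxidations that spare the 6α-hydroxyl.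

## Other disconnections considered

Alternative 1: The cut is C5–C10 and C8–C9, both carbocycles at once, back to the achiral trienyl imide A1. In the forward step the acyl oxazolidinone of A1 would bind in two-point fashion to a chiral bis(oxazoline) complex of Cu(SbF6)2 (divalent copper). An endo transition state with the tether anti to the carbonyl would close rings A and B together and give A2: the E dienophile places the C9 acyl group cis to the C10 methyl, and the E propenyl terminus gives the 8β-methyl.
- In its favour: four stereocentres (C5, C8, C9, C10), two rings and two C–C bonds would arise from an achiral chain in one catalytic step; either enantiomer is accessible; C6 arrives oxygenated; no natural isolate is needed.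
- Against it here: the dienophile is β,β-disubstituted and must form the quaternary C10, the low end of reactivity for this catalyst class, and the silyl enol ether may be cleaved or react stepwise. A2 also lacks what is hardest in the decalin: C8 is a C–H and not a carbinol, C4 still has two methyls, the C6 ketone would have to be reduced to the equatorial alcohol against the normal facial preference, and the acyl carbon C11 must be extended to C12.
- Comparison: on structure the alternative is the better step, creating far more complexity than step 21 (one ring, one C–C bond, one stereocentre), and it is also better in not depending on a natural product. On mechanism, a catalyst-controlled cycloaddition of a weakly activated trisubstituted dienophile is less predictable than a chelate-controlled addition that sets one centre. On step economy it is worse here: the four centres it sets are already present in 1, and making A1 and converting A2 into a compound like 10 would take clearly more operations than the seven steps from 1. The butenolide problem would remain, so the two disconnections are complementary rather than exclusive.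

Alternative 2: The cut is the C18–O bond, traced through C18–Si to a C18–H bond of the gem-dimethyl group. In the forward step the diethyl(hydrido)silyl ether A3 (the same compound as 7), with [Ir(cod)OMe]2 (monovalent iridium), 3,4,7,8-tetramethyl-1,10-phenanthroline and norbornene as hydrogen acceptor, would undergo Si–H oxidative addition, C18–H cleavage and C–Si reductive elimination. The product would be the oxasilinane A4 (the same compound as 8), which oxidation turns into the 6α,18-diol.
- In its favour: it singles out C18 by geometry alone, needs two operations, tolerates the lactone, and allows the use of 1.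
- Against it as the centre of a plan: it forms no skeletal bond and no ring of 31 and sets only C4. The closure asked of the iridium–phenanthroline catalyst is six-membered, whereas that system is best known for five-membered closure onto γ C–H bonds, so the δ-selective rhodium–Xantphos catalyst of step 5 seems the safer choice. The C17 methyl is a conceivable competitor.
- Comparison: this is not a rival of the chosen plan but part of it, since steps 5 and 6 are this disconnection; on the C18 question and on step economy the two are equal. It is the better choice in one respect: it solves the one problem with no classical solution of comparable brevity, whereas step 21 has a stepwise fallback. The chosen key step is stronger on structure (a ring, a C–C bond, a stereocentre) and in placing the base-sensitive group last. Mechanistically both are substrate-directed, one through an O6–Si tether and one through a magnesium chelate.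

Alternative 3: The cut is C4–C5, C9–C10 and C8–O8 (rings A and B and the γ-lactone), back to the acyclic epoxy dienoic acid A5. In the forward step MeAlCl2 would open the 2,2-disubstituted epoxide at C4; the C5=C10 alkene would attack with inversion at C4, C9 would bond to C10, and the carboxyl would trap C8. A chair–chair array with two E alkenes and a pseudo-equatorial C6 silyloxy group should give the trans-fused lactone A6.
- In its favour: the C18 oxygen comes from the epoxide, so no C–H functionalisation is needed; five stereocentres (C4, C5, C8, C9, C10) and three rings would form in one step; A6 is one silylation away from 10; 1 is not needed.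
- Against it here: the allylic silyloxy group sits on the first nucleophilic alkene, lowers its nucleophilicity and can ionise under the Lewis acid. Such epoxides tend to rearrange to aldehydes, partial cyclisation and elimination compete, and the free acid consumes Lewis acid. A5 needs an enantiopure 2,2-disubstituted epoxide, a defined C6 centre matched to it, and two E trisubstituted alkenes.
- Comparison: on structure it is better than both step 21 and the degradation of 1 in bonds formed per step, and avoiding the C–H silylation is a genuine advantage. On mechanism, a cationic cascade through a deactivated alkene is harder to predict than the chelate-controlled addition or any of steps 1–7. On step economy it is at best equal: 10 is reached in seven steps from 1, and A5 would need about as many before the cyclisation. The route from 10 onward would be unchanged, so it does not replace step 21.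

Key step: step 21

Assumption: atoms are numbered as in labdanes (C1–C20; O1', C2'–C5' for the butenolide); C13 and C16 of 31 are new atoms (from 15 and from the titanium methylidene), because C13–C16 of 1 are excised in steps 1 and 2.
Remark on configuration: the threo diol of (2R,3R)-15 maps onto C14/C15 of 31 (14S,15R) without inversion, and chelate-controlled addition to the (15R) aldehyde gives 5'R; no structure needed correction.
Remark on protecting groups: relative to an all-triethylsilyl (TES) pattern, O6, O18 and O14 carry TBS and only O8 carries TES, so that the primary C12 TES ether can be cleaved selectively in step 10 and O14 stays on through the fragment synthesis.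
Remark on 18, 19, 21 and 22: the acetal carbon is expected as a mixture of two epimers; that centre disappears in step 18 and is left open in the SMILES.

## Route

Step 1
Reactants: 1 larixol
Product: 2 6α-hydroxy-14,15-dinorlabd-8(17)-en-13-one
Conditions: KMnO4, MgSO4, acetone/H2O, 0 °C
Reagents that add atoms: none
Why: Permanganate dihydroxylates the unhindered monosubstituted C14=C15 alkene and cleaves the resulting 13,14-glycol (the classical degradation of a tertiary vinyl carbinol to its methyl ketone); the shielded C8=C17 alkene and the hindered 6α-hydroxyl should react more slowly under cold buffered conditions, and no ring stereocentre is touched.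

Step 2
Reactants: 2 6α-hydroxy-14,15-dinorlabd-8(17)-en-13-one
Product: 4 8α,17-epoxy-6α-hydroxy-13,14,15,16-tetranorlabdan-12-yl acetate, via epoxy ketone 3 (not isolated)
Conditions: CF3CO3H [from (CF3CO)2O and H2O2·urea], Na2HPO4, CH2Cl2, 0 °C → rt; aq. NaHCO3
Reagents that add atoms: trifluoroperacetic acid, OOC(=O)C(F)(F)F
Why: Prilezhaev epoxidation of the exocyclic alkene from the α face (the β face is blocked by the axial C10 methyl) fixes the future 8α oxygen, and Baeyer–Villiger oxidation of the methyl ketone, with migration of the primary C12 in preference to methyl, turns C12 into an acetoxy carbon; the phosphate buffer protects the epoxide, and any 6-O-trifluoroacetate is cleaved in the bicarbonate work-up.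

Step 3
Reactants: 4 8α,17-epoxy-6α-hydroxy-13,14,15,16-tetranorlabdan-12-yl acetate
Product: 5 13,14,15,16-tetranorlabdane-6α,8α,12-triol
Conditions: LiAlH4, THF, 0 °C → reflux
Reagents that add atoms: none
Why: Hydride opens the epoxide by SN2 attack at the primary C17, which leaves oxygen on C8 with α configuration and creates the β-methyl C17, and cleaves the acetate reductively; C8 is thus set by the face selectivity of step 2.

Step 4
Reactants: 5 13,14,15,16-tetranorlabdane-6α,8α,12-triol
Product: 6 6α-hydroxy-13,14,15,16-tetranorlabdan-12,8α-olide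
Conditions: TEMPO (cat.), PhI(OAc)2, CH2Cl2, rt
Reagents that add atoms: none
Why: Oxoammonium oxidation is selective for the primary C12 alcohol; the aldehyde is trapped by the tertiary 8α-hydroxyl as a lactol that is oxidised on to the γ-lactone, which ties up O8 and C12 together, while the hindered secondary 6α-hydroxyl should be oxidised much more slowly.

Step 5
Reactants: 6 6α-hydroxy-13,14,15,16-tetranorlabdan-12,8α-olide
Product: 8 oxasilinane lactone (O6 and C18 bridged by SiEt2), via hydridosilyl ether 7 (not isolated)
Conditions: Et2SiH2, [Ir(cod)OMe]2 (cat.), THF, rt; then [Rh(cod)Cl]2 (cat.), Xantphos, norbornene, THF, 100 °C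
Reagents that add atoms: diethylsilane, CC[SiH2]CC
Why: Dehydrogenative silylation of O6 gives the Si–H ether, and rhodium–Xantphos-catalysed intramolecular C–H silylation (the known alcohol-directed silylation of primary C–H bonds δ to oxygen) closes the six-membered oxasilinane; the equatorial 6α oxygen and the equatorial 4α-methyl C18 are syn-pentane-related whereas C19, C20 and C17 are axial and remote, so C18 should be selected and C4 becomes a stereocentre with the silylmethyl group α.

Step 6
Reactants: 8 oxasilinane lactone
Product: 9 6α,18-dihydroxy-13,14,15,16-tetranorlabdan-12,8α-olide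
Conditions: H2O2 (30% aq.), KHCO3, KF, THF/MeOH, 50 °C; mildly acidic work-up
Reagents that add atoms: hydrogen peroxide, OO
Why: Tamao–Fleming oxidation converts the C18–Si bond into C18–OH (the alkoxy group on silicon allows peroxide attack) and frees O6; a primary carbon is oxidised, so no stereocentre is at stake, and the acidic work-up recloses any lactone opened by the basic peroxide.

Step 7
Reactants: 9 6α,18-dihydroxy-13,14,15,16-tetranorlabdan-12,8α-olide
Product: 10 6α,18-bis(tert-butyldimethylsilyloxy)-13,14,15,16-tetranorlabdan-12,8α-olide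
Conditions: TBSOTf, 2,6-lutidine, CH2Cl2, 0 °C → rt
Reagents that add atoms: tert-butyldimethylsilyl triflate, CC(C)(C)[Si](C)(C)OS(=O)(=O)C(F)(F)F
Why: The silyl triflate with a hindered base silylates both the neopentyl primary O18 and the hindered secondary O6; TBS is chosen so that these ethers outlast the later selective cleavage of a primary TES ether.

Step 8
Reactants: 10 6α,18-bis(tert-butyldimethylsilyloxy)-13,14,15,16-tetranorlabdan-12,8α-olide
Product: 11 6α,18-bis(tert-butyldimethylsilyloxy)-13,14,15,16-tetranorlabdane-8α,12-diol
Conditions: LiAlH4, THF, 0 °C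
Reagents that add atoms: none
Why: Hydride reduction of the γ-lactone gives the primary C12 alcohol and releases the tertiary 8α-hydroxyl; TBS ethers are inert to LiAlH4 at this temperature.

Step 9
Reactants: 11 6α,18-bis(tert-butyldimethylsilyloxy)-13,14,15,16-tetranorlabdane-8α,12-diol
Product: 12 6α,18-bis(tert-butyldimethylsilyloxy)-8α,12-bis(triethylsilyloxy)-13,14,15,16-tetranorlabdane
Conditions: TESOTf, 2,6-lutidine, CH2Cl2, −78 → 0 °C
Reagents that add atoms: triethylsilyl triflate, CC[Si](CC)(CC)OS(=O)(=O)C(F)(F)F
Why: The triflate is reactive enough to silylate the tertiary 8α-hydroxyl along with the primary one; O8 must be blocked before C12 is activated, because a free 8α-hydroxyl would close the C8–O–C12 tetrahydrofuran with any C12 electrophile.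

Step 10
Reactants: 12 6α,18-bis(tert-butyldimethylsilyloxy)-8α,12-bis(triethylsilyloxy)-13,14,15,16-tetranorlabdane
Product: 13 6α,18-bis(tert-butyldimethylsilyloxy)-8α-(triethylsilyloxy)-13,14,15,16-tetranorlabdan-12-ol
Conditions: PPTS (cat.), MeOH/CH2Cl2, 0 °C
Reagents that add atoms: none
Why: Acid-catalysed methanolysis should remove the unhindered primary TES ether far faster than the tertiary TES ether or the TBS ethers (steric control of solvolysis rate).

Step 11
Reactants: 13 6α,18-bis(tert-butyldimethylsilyloxy)-8α-(triethylsilyloxy)-13,14,15,16-tetranorlabdan-12-ol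
Product: 14 12-iodo-6α,18-bis(tert-butyldimethylsilyloxy)-8α-(triethylsilyloxy)-13,14,15,16-tetranorlabdane
Conditions: I2, PPh3, imidazole, CH2Cl2, 0 °C → rt
Reagents that add atoms: iodine, II
Why: Appel-type iodination: the alkoxyphosphonium at the primary C12 is displaced by iodide (SN2); the silylated O8 is a poor nucleophile and should not cyclise under these buffered conditions.

Step 12
Reactants: 15 diethyl L-tartrate
Product: 16 diethyl (2R,3R)-2-(tert-butyldimethylsilyloxy)-3-hydroxybutanedioate
Conditions: TBSCl (1.0 equiv), imidazole, DMF, 0 °C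
Reagents that add atoms: tert-butyldimethylsilyl chloride, CC(C)(C)[Si](C)(C)Cl
Why: The two hydroxyls of the C2-symmetric diester are equivalent, so monosilylation raises no regiochemical question, and the second silylation is retarded by the adjacent bulky silyl ether; the stereocentres are not involved.

Step 13
Reactants: 16 diethyl (2R,3R)-2-(tert-butyldimethylsilyloxy)-3-hydroxybutanedioate
Product: 17 ethyl (2R,3S)-2-(tert-butyldimethylsilyloxy)-3,4-dihydroxybutanoate
Conditions: BH3·SMe2, NaBH4 (cat.), THF, 0 °C → rt; MeOH
Reagents that add atoms: none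
Why: Hydroxyl-directed borane reduction: the free hydroxyl (future O15) forms an alkoxyborane that delivers hydride through a five-membered chelate only to the ester on its own carbon, so the ester next to the silyl ether (future C13) survives and the two termini are differentiated without touching C14 or C15.

Step 14
Reactants: 17 ethyl (2R,3S)-2-(tert-butyldimethylsilyloxy)-3,4-dihydroxybutanoate
Product: 18 ethyl (2R)-2-(tert-butyldimethylsilyloxy)-2-[(4S)-2-(4-methoxyphenyl)-1,3-dioxolan-4-yl]acetate
Conditions: 4-MeOC6H4CH(OMe)2, PPTS (cat.), CH2Cl2, rt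
Reagents that add atoms: 4-methoxybenzaldehyde dimethyl acetal, COC(OC)c1ccc(OC)cc1
Why: Acid-catalysed transacetalisation onto the terminal 1,2-diol gives the five-membered 4-methoxybenzylidene acetal (two epimers at the acetal carbon, both used); the acetal stores the PMB group that O15 needs later and blocks O5', and fast acetalisation should pre-empt γ-lactonisation of the hydroxy ester.

Step 15
Reactants: 18 ethyl (2R)-2-(tert-butyldimethylsilyloxy)-2-[(4S)-2-(4-methoxyphenyl)-1,3-dioxolan-4-yl]acetate
Product: 19 (2R)-2-(tert-butyldimethylsilyloxy)-N-methoxy-2-[(4S)-2-(4-methoxyphenyl)-1,3-dioxolan-4-yl]-N-methylacetamide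
Conditions: MeNH(OMe)·HCl, i-PrMgCl, THF, −20 → 0 °C
Reagents that add atoms: N,O-dimethylhydroxylamine hydrochloride, CNOC.Cl
Why: The chloromagnesium amide of N,O-dimethylhydroxylamine acylates the ester at low temperature to give the Weinreb amide; the α-silyloxy centre (future C14) should not be enolised under these conditions.

Step 16
Reactants: 14 12-iodo-6α,18-bis(tert-butyldimethylsilyloxy)-8α-(triethylsilyloxy)-13,14,15,16-tetranorlabdane; 19 (2R)-2-(tert-butyldimethylsilyloxy)-N-methoxy-2-[(4S)-2-(4-methoxyphenyl)-1,3-dioxolan-4-yl]-N-methylacetamide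
Product: 21 C13 ketone (decalin C12 joined to the amide carbonyl; 14-OTBS; O15/O5' as the 4-methoxybenzylidene acetal), via alkyllithium 20 (not isolated)
Conditions: 14, t-BuLi (2 equiv), Et2O, −78 °C; then 19, THF, −78 → −40 °C; aq. NH4Cl
Reagents that add atoms: none
Why: Iodine–lithium exchange (the second equivalent of t-BuLi destroys t-BuI) gives the primary alkyllithium, which adds once to the Weinreb amide because the five-membered N-methoxy chelate is stable until work-up; this forms C12–C13, and at −78 °C the alkyllithium should neither attack the silyl ethers nor epimerise C14.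

Step 17
Reactants: 21 C13 ketone
Product: 22 C13 methylene compound (14-OTBS; O15/O5' 4-methoxybenzylidene acetal)
Conditions: Cp2TiMe2, toluene, 65 °C, dark
Reagents that add atoms: dimethyltitanocene Cp2TiMe2, [CH3-].[CH3-].[Ti+4].c1cc[cH-]c1.c1cc[cH-]c1
Why: Petasis methylenation: thermolysis of Cp2TiMe2 gives the titanium methylidene, which adds [2+2] to the ketone and cycloreverts to the C13=C16 alkene; the reagent is non-basic, so C14 should not epimerise and the β-oxygen should not eliminate, and it tolerates silyl ethers and the acetal.

Step 18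
Reactants: 22 C13 methylene compound
Product: 23 C5' primary alcohol with the PMB ether on O15 (14-OTBS)
Conditions: i-Bu2AlH, CH2Cl2, −78 → 0 °C
Reagents that add atoms: none
Why: Reductive opening of the arylidene acetal: aluminium coordinates the less hindered primary oxygen O5', the C–O5' bond ionises to an oxocarbenium ion on O15 and hydride reduces it, which should leave the PMB ether on the secondary O15 and the free primary alcohol at C5'; both acetal epimers converge.

Step 19
Reactants: 23 C5' primary alcohol
Product: 24 C5' aldehyde (14-OTBS, 15-OPMB, 6,18-di-OTBS, 8-OTES)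
Conditions: Dess–Martin periodinane, NaHCO3, CH2Cl2, 0 °C → rt; used crude
Reagents that add atoms: none
Why: Buffered Dess–Martin oxidation gives the α-alkoxy aldehyde without acid or base that could epimerise C15 or eliminate the β-silyloxy group; the aldehyde is used at once.

Step 20
Reactants: 25 ethyl but-2-ynoate
Product: 26 ethyl (Z)-3-iodobut-2-enoate
Conditions: NaI, AcOH, 115 °C
Reagents that add atoms: sodium iodide, [Na+].[I-]
Why: Conjugate hydroiodination of the ynoate: iodide adds to C3 and the allenolate is protonated anti, which places iodine cis to the ester (Z) as later lactonisation requires.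

Step 21
Reactants: 24 C5' aldehyde; 26 ethyl (Z)-3-iodobut-2-enoate
Product: 29 protected butenolide (14-OTBS, 15-OPMB, 6,18-di-OTBS, 8-OTES; 5'R), via alkenylmagnesium chloride 27 (not isolated), via magnesium alkoxide 28 (not isolated)
Conditions: 26, i-PrMgCl·LiCl, THF, −40 °C; then 24 premixed with MgBr2·OEt2, CH2Cl2, −78 °C → rt; aq. NH4Cl
Reagents that add atoms: none
Why: Iodine–magnesium exchange on 26 at −40 °C gives the ester-chelated alkenylmagnesium 27 with retention of the Z geometry. Addition of 27 to the aldehyde carbon of 24 forms C4'–C5' and gives alkoxide 28. Because the carbinol carbon and the ester are cis on C3'=C4', 28 closes the butenolide by 5-exo-trig acyl substitution at C2' with loss of ethoxide. The closest known reaction type is the one-pot butenolide synthesis from β-magnesiated Z enoates and aldehydes. C5' is set by the Cram chelate: magnesium, reinforced by MgBr2·OEt2, bridges the aldehyde oxygen and the PMB ether oxygen on C15, and the alkenyl group enters anti to the C14 branch, which gives the 15,5'-syn (5'R) isomer. The bulky TBS ether on O14 does not compete for magnesium, so a β-chelate is suppressed. Chemoselectivity is secured because 24 holds no other electrophile or acidic hydrogen and the cold, weakly basic reagent should not enolise the aldehyde.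

Step 22
Reactants: 29 protected butenolide
Product: 30 15-hydroxy butenolide (14-OTBS, 6,18-di-OTBS, 8-OTES)
Conditions: DDQ, CH2Cl2/pH 7 phosphate buffer, 0 °C → rt
Reagents that add atoms: none
Why: Oxidative PMB cleavage: hydride abstraction from the electron-rich benzylic position gives an oxocarbenium ion that water hydrolyses to the C15 alcohol and anisaldehyde; the neutral buffered medium should spare the butenolide, the silyl ethers and the isolated alkene.

Step 23
Reactants: 30 15-hydroxy butenolide
Product: 31 target, (14S,15R,5'R)-configured 6α,8α,14,15,18-pentahydroxy butenolide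
Conditions: HF·pyridine, pyridine, THF, 0 °C → rt
Reagents that add atoms: none
Why: Fluoride cleaves the three TBS ethers and the tertiary TES ether under buffered, mildly acidic conditions, which avoid the base that would epimerise C5' or open the butenolide and the strong acid that would ionise the tertiary C8 or allylic C14 alcohol; no stereocentre is affected.

## Compound list

1 | larixol, (13S)-labda-8(17),14-diene-6α,13-diol | C=C[C@@](C)(O)CC[C@@H]1[C@@]2(C)CCCC(C)(C)[C@@H]2[C@@H](O)CC1=C | starting material
2 | 6α-hydroxy-14,15-dinorlabd-8(17)-en-13-one | CC(=O)CC[C@@H]1[C@@]2(C)CCCC(C)(C)[C@@H]2[C@@H](O)CC1=C | intermediate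
3 | epoxy ketone, 8α,17-epoxy-6α-hydroxy-14,15-dinorlabdan-13-one | CC(=O)CC[C@@H]1[C@@]2(C)CCCC(C)(C)[C@@H]2[C@@H](O)C[C@@]1(C3)O3 | intermediate
4 | 8α,17-epoxy-6α-hydroxy-13,14,15,16-tetranorlabdan-12-yl acetate | CC(=O)OCC[C@@H]1[C@@]2(C)CCCC(C)(C)[C@@H]2[C@@H](O)C[C@@]1(C3)O3 | intermediate
5 | 13,14,15,16-tetranorlabdane-6α,8α,12-triol | OCC[C@@H]1[C@@]2(C)CCCC(C)(C)[C@@H]2[C@@H](O)C[C@@]1(C)O | intermediate
6 | 6α-hydroxy-13,14,15,16-tetranorlabdan-12,8α-olide | O=C1C[C@@H]2[C@@]3(C)CCCC(C)(C)[C@@H]3[C@@H](O)C[C@@]2(C)O1 | intermediate
7 | hydridosilyl ether, 6α-(diethylsilyloxy) lactone | O=C1C[C@@H]2[C@@]3(C)CCCC(C)(C)[C@@H]3[C@@H](O[SiH](CC)CC)C[C@@]2(C)O1 | intermediate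
8 | oxasilinane lactone, O6 and C18 (4α-CH2) bridged by SiEt2 | O=C1C[C@@H]2[C@@]3(C)CCC[C@@](C)(C[Si]4(CC)CC)[C@@H]3[C@@H](O4)C[C@@]2(C)O1 | intermediate
9 | 6α,18-dihydroxy-13,14,15,16-tetranorlabdan-12,8α-olide | O=C1C[C@@H]2[C@@]3(C)CCC[C@@](C)(CO)[C@@H]3[C@@H](O)C[C@@]2(C)O1 | intermediate
10 | 6α,18-bis(tert-butyldimethylsilyloxy)-13,14,15,16-tetranorlabdan-12,8α-olide | O=C1C[C@@H]2[C@@]3(C)CCC[C@@](C)(CO[Si](C)(C)C(C)(C)C)[C@@H]3[C@@H](O[Si](C)(C)C(C)(C)C)C[C@@]2(C)O1 | intermediate
11 | 6α,18-bis(tert-butyldimethylsilyloxy)-13,14,15,16-tetranorlabdane-8α,12-diol | OCC[C@@H]1[C@@]2(C)CCC[C@@](C)(CO[Si](C)(C)C(C)(C)C)[C@@H]2[C@@H](O[Si](C)(C)C(C)(C)C)C[C@@]1(C)O | intermediate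
12 | 6α,18-bis(tert-butyldimethylsilyloxy)-8α,12-bis(triethylsilyloxy)-13,14,15,16-tetranorlabdane | CC[Si](CC)(CC)OCC[C@@H]1[C@@]2(C)CCC[C@@](C)(CO[Si](C)(C)C(C)(C)C)[C@@H]2[C@@H](O[Si](C)(C)C(C)(C)C)C[C@@]1(C)O[Si](CC)(CC)CC | intermediate
13 | 6α,18-bis(tert-butyldimethylsilyloxy)-8α-(triethylsilyloxy)-13,14,15,16-tetranorlabdan-12-ol | OCC[C@@H]1[C@@]2(C)CCC[C@@](C)(CO[Si](C)(C)C(C)(C)C)[C@@H]2[C@@H](O[Si](C)(C)C(C)(C)C)C[C@@]1(C)O[Si](CC)(CC)CC | intermediate
14 | 12-iodo-6α,18-bis(tert-butyldimethylsilyloxy)-8α-(triethylsilyloxy)-13,14,15,16-tetranorlabdane | ICC[C@@H]1[C@@]2(C)CCC[C@@](C)(CO[Si](C)(C)C(C)(C)C)[C@@H]2[C@@H](O[Si](C)(C)C(C)(C)C)C[C@@]1(C)O[Si](CC)(CC)CC | intermediate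
15 | diethyl L-tartrate, diethyl (2R,3R)-2,3-dihydroxybutanedioate | CCOC(=O)[C@H](O)[C@@H](O)C(=O)OCC | starting material
16 | diethyl (2R,3R)-2-(tert-butyldimethylsilyloxy)-3-hydroxybutanedioate | CCOC(=O)[C@H](O[Si](C)(C)C(C)(C)C)[C@@H](O)C(=O)OCC | intermediate
17 | ethyl (2R,3S)-2-(tert-butyldimethylsilyloxy)-3,4-dihydroxybutanoate | CCOC(=O)[C@H](O[Si](C)(C)C(C)(C)C)[C@@H](O)CO | intermediate
18 | ethyl (2R)-2-(tert-butyldimethylsilyloxy)-2-[(4S)-2-(4-methoxyphenyl)-1,3-dioxolan-4-yl]acetate, acetal epimers | CCOC(=O)[C@H](O[Si](C)(C)C(C)(C)C)[C@@H]1COC(c2ccc(OC)cc2)O1 | intermediate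
19 | (2R)-2-(tert-butyldimethylsilyloxy)-N-methoxy-2-[(4S)-2-(4-methoxyphenyl)-1,3-dioxolan-4-yl]-N-methylacetamide, acetal epimers | CON(C)C(=O)[C@H](O[Si](C)(C)C(C)(C)C)[C@@H]1COC(c2ccc(OC)cc2)O1 | intermediate
20 | alkyllithium, 12-lithio derivative of 14 | [Li]CC[C@@H]1[C@@]2(C)CCC[C@@](C)(CO[Si](C)(C)C(C)(C)C)[C@@H]2[C@@H](O[Si](C)(C)C(C)(C)C)C[C@@]1(C)O[Si](CC)(CC)CC | intermediate
21 | C13 ketone; 6α,18-di-OTBS, 8α-OTES, 14-OTBS, O15/O5' 4-methoxybenzylidene acetal; C14 and C15 as in 31 | O=C(CC[C@@H]1[C@@]2(C)CCC[C@@](C)(CO[Si](C)(C)C(C)(C)C)[C@@H]2[C@@H](O[Si](C)(C)C(C)(C)C)C[C@@]1(C)O[Si](CC)(CC)CC)[C@H](O[Si](C)(C)C(C)(C)C)[C@@H]1COC(c2ccc(OC)cc2)O1 | intermediate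
22 | C13 methylene compound; protecting groups as in 21 | C=C(CC[C@@H]1[C@@]2(C)CCC[C@@](C)(CO[Si](C)(C)C(C)(C)C)[C@@H]2[C@@H](O[Si](C)(C)C(C)(C)C)C[C@@]1(C)O[Si](CC)(CC)CC)[C@H](O[Si](C)(C)C(C)(C)C)[C@@H]1COC(c2ccc(OC)cc2)O1 | intermediate
23 | C5' primary alcohol; 15-OPMB, 14-OTBS, 6α,18-di-OTBS, 8α-OTES | C=C(CC[C@@H]1[C@@]2(C)CCC[C@@](C)(CO[Si](C)(C)C(C)(C)C)[C@@H]2[C@@H](O[Si](C)(C)C(C)(C)C)C[C@@]1(C)O[Si](CC)(CC)CC)[C@H](O[Si](C)(C)C(C)(C)C)[C@@H](OCc1ccc(OC)cc1)CO | intermediate
24 | C5' aldehyde; 15-OPMB, 14-OTBS, 6α,18-di-OTBS, 8α-OTES | C=C(CC[C@@H]1[C@@]2(C)CCC[C@@](C)(CO[Si](C)(C)C(C)(C)C)[C@@H]2[C@@H](O[Si](C)(C)C(C)(C)C)C[C@@]1(C)O[Si](CC)(CC)CC)[C@H](O[Si](C)(C)C(C)(C)C)[C@@H](OCc1ccc(OC)cc1)C=O | intermediate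
25 | ethyl but-2-ynoate | CC#CC(=O)OCC | starting material
26 | ethyl (Z)-3-iodobut-2-enoate | CCOC(=O)/C=C(/C)I | intermediate
27 | alkenylmagnesium chloride, ethyl (Z)-3-(chloromagnesio)but-2-enoate | CCOC(=O)/C=C(/C)[Mg]Cl | intermediate
28 | magnesium alkoxide, open-chain (Z)-hydroxy ester adduct at C5' as its chloromagnesium salt | C=C(CC[C@@H]1[C@@]2(C)CCC[C@@](C)(CO[Si](C)(C)C(C)(C)C)[C@@H]2[C@@H](O[Si](C)(C)C(C)(C)C)C[C@@]1(C)O[Si](CC)(CC)CC)[C@H](O[Si](C)(C)C(C)(C)C)[C@@H](OCc1ccc(OC)cc1)[C@H](O[Mg]Cl)/C(C)=C\C(=O)OCC | intermediate
29 | protected butenolide; 15-OPMB, 14-OTBS, 6α,18-di-OTBS, 8α-OTES; 5'R | C=C(CC[C@@H]1[C@@]2(C)CCC[C@@](C)(CO[Si](C)(C)C(C)(C)C)[C@@H]2[C@@H](O[Si](C)(C)C(C)(C)C)C[C@@]1(C)O[Si](CC)(CC)CC)[C@H](O[Si](C)(C)C(C)(C)C)[C@@H](OCc1ccc(OC)cc1)[C@@H]1OC(=O)C=C1C | intermediate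
30 | 15-hydroxy butenolide; 14-OTBS, 6α,18-di-OTBS, 8α-OTES | C=C(CC[C@@H]1[C@@]2(C)CCC[C@@](C)(CO[Si](C)(C)C(C)(C)C)[C@@H]2[C@@H](O[Si](C)(C)C(C)(C)C)C[C@@]1(C)O[Si](CC)(CC)CC)[C@H](O[Si](C)(C)C(C)(C)C)[C@@H](O)[C@@H]1OC(=O)C=C1C | intermediate
31 | target CNP0301623.1, (14S,15R,5'R) | C=C(CC[C@@H]1[C@@]2(C)CCC[C@@](C)(CO)[C@@H]2[C@@H](O)C[C@@]1(C)O)[C@H](O)[C@@H](O)[C@@H]1OC(=O)C=C1C | target

## Step count and least certain steps

Total: 23 steps. Longest linear sequence: 18 steps from 1 (steps 1–11, 16–19 and 21–23).

Step 21 (key step). The most likely failure is erosion of facial selectivity: THF competes with the PMB oxygen for magnesium, and the open Felkin–Anh pathway leads to the C5' epimer. A slow addition could also allow epimerisation at C15 or loss of the β-silyloxy group. The fallback sets out from 24 and returns at 29. Lithiated ethyl propiolate (LiHMDS, THF, −78 °C) adds to give the γ-hydroxy ynoate F1 as a mixture at C5'. Dess–Martin oxidation gives the ynone F2. Corey–Bakshi–Shibata reduction, with the oxazaborolidine enantiomer that delivers the 5'R carbinol, gives the propargylic alcohol F3, so C5' is set by the catalyst and no longer by the chelate. Me2CuLi (THF, −78 °C) then adds syn across the triple bond with methyl at C4', which places the carbinol carbon cis to the ester, and the alkoxide lactonises to 29.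

Step 5. The risks are low conversion, silylation at a competing site (the C17 methyl or a ring methylene), and reduction of the lactone by the hydrosilane. The fallback sets out from 6 and returns at 9 by a Barton reaction. Nitrosation (NOCl, pyridine) gives the nitrite ester F4. Photolysis generates the 6α-alkoxyl radical, which abstracts hydrogen from C18 through a six-membered transition state favoured by the same geometry; nitroso–oxime tautomerisation gives the C18 oxime F5. Deoximation (aq. TiCl3, NH4OAc) gives the hydroxy aldehyde F6, in equilibrium with its 6,18-lactol, and NaBH4 reduces it to 9.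

Step 2. The risks are acid-induced opening or rearrangement of the spiro-epoxide during the slower Baeyer–Villiger oxidation, and incomplete oxygen insertion. The fallback sets out from 2 and returns at 5. Mukaiyama hydration (Co(acac)2, PhSiH3, O2) of the exocyclic alkene gives the 8α-hydroxy ketone F7, with oxygen delivered to the tertiary radical from the α face. Acid-catalysed dehydration of its hemiketal (TsOH, toluene) gives the cyclic enol ether F8. Ozonolysis (O3, then Me2S) cleaves C12=C13 to the 8α-acetoxy aldehyde F9, and LiAlH4 reduces the aldehyde and removes the acetate to give 5.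

Step 18. The risk is opening of the acetal in the opposite sense, by coordination of aluminium at O15 assisted by O14, which would place the PMB group on O5'. The fallback sets out from 22 and returns at 24. Methanolysis of the acetal (PPTS, MeOH) gives the diol F10. Selective silylation of the primary hydroxyl (TESCl, imidazole, −40 °C) gives the primary TES ether F11. 4-Methoxybenzylation of O15 with PMB trichloroacetimidate and catalytic La(OTf)3 gives the PMB ether F12. Swern oxidation, which converts primary TES ethers directly into aldehydes while sparing the other silyl ethers, gives 24.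

Step 16. The risks are loss of the alkyllithium by protonation, Wurtz-type coupling with t-BuI, or migration of the triethylsilyl group from O8 to C12 (retro-Brook type, six-membered transition state) before acylation. The fallback sets out from 14 and 18 and returns at 21 by a Fukuyama coupling. Zinc insertion (Zn, LiCl, THF) converts 14 into the alkylzinc iodide F13, which does not attack silyl ethers. 18 is saponified (LiOH) to the acid F14 and converted (EtSH, DCC, DMAP) into the S-ethyl thioester F15. PdCl2(PPh3)2-catalysed coupling of F13 with F15 gives 21.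

## Further compounds

F1 | step 21 | γ-hydroxy ynoate from 24 and ethyl propiolate, C5' epimers | C=C(CC[C@@H]1[C@@]2(C)CCC[C@@](C)(CO[Si](C)(C)C(C)(C)C)[C@@H]2[C@@H](O[Si](C)(C)C(C)(C)C)C[C@@]1(C)O[Si](CC)(CC)CC)[C@H](O[Si](C)(C)C(C)(C)C)[C@@H](OCc1ccc(OC)cc1)C(O)C#CC(=O)OCC
F2 | step 21 | ynone at C5' | C=C(CC[C@@H]1[C@@]2(C)CCC[C@@](C)(CO[Si](C)(C)C(C)(C)C)[C@@H]2[C@@H](O[Si](C)(C)C(C)(C)C)C[C@@]1(C)O[Si](CC)(CC)CC)[C@H](O[Si](C)(C)C(C)(C)C)[C@@H](OCc1ccc(OC)cc1)C(=O)C#CC(=O)OCC
F3 | step 21 | (5'R) propargylic alcohol | C=C(CC[C@@H]1[C@@]2(C)CCC[C@@](C)(CO[Si](C)(C)C(C)(C)C)[C@@H]2[C@@H](O[Si](C)(C)C(C)(C)C)C[C@@]1(C)O[Si](CC)(CC)CC)[C@H](O[Si](C)(C)C(C)(C)C)[C@@H](OCc1ccc(OC)cc1)[C@H](O)C#CC(=O)OCC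
F4 | step 5 | 6α-nitrite ester of 6 | O=C1C[C@@H]2[C@@]3(C)CCCC(C)(C)[C@@H]3[C@@H](ON=O)C[C@@]2(C)O1
F5 | step 5 | C18 oxime of the 6α-hydroxy lactone | O=C1C[C@@H]2[C@@]3(C)CCC[C@@](C)(C=NO)[C@@H]3[C@@H](O)C[C@@]2(C)O1
F6 | step 5 | 6α-hydroxy-18-oxo lactone (hydroxy aldehyde) | O=C1C[C@@H]2[C@@]3(C)CCC[C@@](C)(C=O)[C@@H]3[C@@H](O)C[C@@]2(C)O1
F7 | step 2 | 6α,8α-dihydroxy-14,15-dinorlabdan-13-one | CC(=O)CC[C@@H]1[C@@]2(C)CCCC(C)(C)[C@@H]2[C@@H](O)C[C@@]1(C)O
F8 | step 2 | cyclic enol ether, 8α,13-epoxy-14,15-dinorlabd-12-en-6α-ol | CC1=CC[C@@H]2[C@@]3(C)CCCC(C)(C)[C@@H]3[C@@H](O)C[C@@]2(C)O1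
F9 | step 2 | 8α-acetoxy-6α-hydroxy-13,14,15,16-tetranorlabdan-12-al | O=CC[C@@H]1[C@@]2(C)CCCC(C)(C)[C@@H]2[C@@H](O)C[C@@]1(C)OC(C)=O
F10 | step 18 | 15,5'-diol from 22 | C=C(CC[C@@H]1[C@@]2(C)CCC[C@@](C)(CO[Si](C)(C)C(C)(C)C)[C@@H]2[C@@H](O[Si](C)(C)C(C)(C)C)C[C@@]1(C)O[Si](CC)(CC)CC)[C@H](O[Si](C)(C)C(C)(C)C)[C@@H](O)CO
F11 | step 18 | 5'-O-triethylsilyl ether, 15-OH free | C=C(CC[C@@H]1[C@@]2(C)CCC[C@@](C)(CO[Si](C)(C)C(C)(C)C)[C@@H]2[C@@H](O[Si](C)(C)C(C)(C)C)C[C@@]1(C)O[Si](CC)(CC)CC)[C@H](O[Si](C)(C)C(C)(C)C)[C@@H](O)CO[Si](CC)(CC)CC
F12 | step 18 | 15-O-PMB, 5'-O-triethylsilyl ether | C=C(CC[C@@H]1[C@@]2(C)CCC[C@@](C)(CO[Si](C)(C)C(C)(C)C)[C@@H]2[C@@H](O[Si](C)(C)C(C)(C)C)C[C@@]1(C)O[Si](CC)(CC)CC)[C@H](O[Si](C)(C)C(C)(C)C)[C@@H](OCc1ccc(OC)cc1)CO[Si](CC)(CC)CC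
F13 | step 16 | alkylzinc iodide from 14 | I[Zn]CC[C@@H]1[C@@]2(C)CCC[C@@](C)(CO[Si](C)(C)C(C)(C)C)[C@@H]2[C@@H](O[Si](C)(C)C(C)(C)C)C[C@@]1(C)O[Si](CC)(CC)CC
F14 | step 16 | carboxylic acid from 18 | OC(=O)[C@H](O[Si](C)(C)C(C)(C)C)[C@@H]1COC(c2ccc(OC)cc2)O1
F15 | step 16 | S-ethyl thioester | CCSC(=O)[C@H](O[Si](C)(C)C(C)(C)C)[C@@H]1COC(c2ccc(OC)cc2)O1
A1 | alternative 1 | 3-[(2E,8Z,10E)-3,7,7-trimethyl-9-(triisopropylsilyloxy)dodeca-2,8,10-trienoyl]oxazolidin-2-one | O=C1OCCN1C(=O)/C=C(\C)CCCC(C)(C)/C=C(O[Si](C(C)C)(C(C)C)C(C)C)/C=C/C
A2 | alternative 1 | trans-decalin silyl enol ether with C9 acyl oxazolidinone | O=C1OCCN1C(=O)[C@@H]1[C@@]2(C)CCCC(C)(C)[C@@H]2C(O[Si](C(C)C)(C(C)C)C(C)C)=C[C@@H]1C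
A3 | alternative 2 | 6α-(diethylsilyloxy) lactone, identical with 7 | O=C1C[C@@H]2[C@@]3(C)CCCC(C)(C)[C@@H]3[C@@H](O[SiH](CC)CC)C[C@@]2(C)O1
A4 | alternative 2 | oxasilinane-bridged lactone, identical with 8 | O=C1C[C@@H]2[C@@]3(C)CCC[C@@](C)(C[Si]4(CC)CC)[C@@H]3[C@@H](O4)C[C@@]2(C)O1
A5 | alternative 3 | (3E,6S,7E)-6-(tert-butyldimethylsilyloxy)-4,8-dimethyl-11-[(2R)-2-methyloxiran-2-yl]undeca-3,7-dienoic acid | OC(=O)C/C=C(\C)C[C@H](O[Si](C)(C)C(C)(C)C)/C=C(\C)CCC[C@]1(C)CO1
A6 | alternative 3 | 6α-(tert-butyldimethylsilyloxy)-18-hydroxy tricyclic γ-lactone | O=C1C[C@@H]2[C@@]3(C)CCC[C@@](C)(CO)[C@@H]3[C@@H](O[Si](C)(C)C(C)(C)C)C[C@@]2(C)O1
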